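**Retrosynthetic overview**
1. Target 44 ⇒ tricyclic β-hydroxy ketone 34. The C7/C9 anti-diol monoester comes from an Evans–Tishchenko reaction with isovaleraldehyde, followed by senecioylation. The C1 enone is made last by oxidation and Saegusa–Ito dehydrogenation.
2. 34 ⇒ cycloheptenone 32 by catalyst-controlled β-borylation and oxidation at C9. 32 ⇒ keto aldehyde 30 by intramolecular aldol condensation (C8–C9), so the seven-membered ring is formed last.
3. 30 ⇒ bicyclo[3.1.1]heptan-6-one 15. C5–C6 is made by olefination, C5 is set by OH-directed hydrogenation, and C6 is dimethylated as the ester enolate.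
4. 15 ⇒ acid 12 by intramolecular vinylketene/alkene [2+2]. The cyclobutane and the six-membered ring are formed together, first.
5. 12 ⇒ enal 5 + silyl dienolate 8 by an intermolecular catalytic asymmetric vinylogous Mukaiyama aldol (C1–C2). The carbinol centre it creates controls the whole core.

Labels: C1–C11 follow the longipinane numbering of the target. C1 is the C=O, C2=C3(CH3) the alkene, C4 and C11 the bridgeheads, C5 the CH bearing C6(CH3)2, C7 the O-senecioyl carbon, C8 the CH2, C9 the O-isovaleryl carbon and C10 the quaternary C(CH3). "Syn" means lying over the bridge C1–C2–C3. "Anti" means pointing away from it, toward the opposite one-carbon bridge.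

Assumption: in the catalyst-controlled steps 6 and 22, and in the oxazaborolidine fallbacks, the catalyst antipode used is the one that gives the drawn configuration; both antipodes are commercial.

**Step 1**
Reactants: 1 prenyl acetate (3-methylbut-2-en-1-yl acetate)
Product: 2 (2E)-4-hydroxy-3-methylbut-2-en-1-yl acetate
Conditions: SeO2 (0.1 equiv), salicylic acid (0.1 equiv), t-BuOOH (3 equiv), CH2Cl2, rt
Reagents that add atoms: tert-butyl hydroperoxide, CC(C)(C)OO
Why: The Sharpless–Umbreit allylic oxidation (ene reaction then [2,3]-shift) hydroxylates only the methyl group trans to the chain, which fixes the E geometry that later becomes the C10 configuration.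

**Step 2**
Reactants: 2 (2E)-4-hydroxy-3-methylbut-2-en-1-yl acetate
Product: 3 (2E)-4-(benzyloxy)-3-methylbut-2-en-1-yl acetate
Conditions: BnOC(=NH)CCl3 (1.3 equiv), TfOH (0.05 equiv), CH2Cl2/cyclohexane, 0 °C to rt
Reagents that add atoms: benzyl 2,2,2-trichloroacetimidate, N=C(OCc1ccccc1)C(Cl)(Cl)Cl
Why: Acid-catalysed imidate benzylation protects the future C9 oxygen without the base that would move or cleave the acetate.

**Step 3**
Reactants: 3 (2E)-4-(benzyloxy)-3-methylbut-2-en-1-yl acetate
Product: 4 (2E)-4-(benzyloxy)-3-methylbut-2-en-1-ol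
Conditions: K2CO3 (0.2 equiv), MeOH, 0 °C to rt
Reagents that add atoms: none
Why: Zemplén-type transesterification removes the acetate and leaves the benzyl ether and the alkene geometry untouched.

**Step 4**
Reactants: 4 (2E)-4-(benzyloxy)-3-methylbut-2-en-1-ol
Product: 5 (2E)-4-(benzyloxy)-3-methylbut-2-enal
Conditions: MnO2 (15 equiv), CH2Cl2, rt
Reagents that add atoms: none
Why: MnO2 oxidises the allylic alcohol selectively to the enal under neutral conditions that keep the E alkene.

**Step 5**
Reactants: 6 methyl 3-methylbut-2-enoate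
Product: 8 tert-butyl[(1-methoxy-3-methylbuta-1,3-dien-1-yl)oxy]dimethylsilane, via lithium dienolate 7 (not isolated)
Conditions: LiN(iPr)2 (1.1 equiv), THF, −78 °C; TBSCl (1.2 equiv), DMPU, −78 °C to rt
Reagents that add atoms: tert-butyldimethylsilyl chloride, CC(C)(C)[Si](C)(C)Cl
Why: Kinetic γ-deprotonation of the senecioate and O-silylation give the standard silyl dienolate for vinylogous aldol chemistry.

**Step 6 (key fragment union)**
Reactants: 5 (2E)-4-(benzyloxy)-3-methylbut-2-enal; 8 silyl dienolate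
Product: 10 methyl (2E,5S,6E)-8-(benzyloxy)-5-hydroxy-3,7-dimethylocta-2,6-dienoate, via trichlorosilyl ether 9 (not isolated)
Conditions: SiCl4 (1.1 equiv), Denmark binaphthyldiamine-derived bisphosphoramide (Si-face-selective antipode, 0.05 equiv), iPr2NEt (0.1 equiv), CH2Cl2, −78 °C; aqueous work-up
Reagents that add atoms: none
Why: In this catalytic enantioselective vinylogous Mukaiyama aldol the chiral phosphoramide-bound silyl cation activates the conjugated aldehyde, the dienolate reacts only at its γ-carbon to form C1–C2 and the E-enoate, and Si-face attack sets the (S)-carbinol at C1.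

**Step 7**
Reactants: 10 methyl (2E,5S,6E)-8-(benzyloxy)-5-hydroxy-3,7-dimethylocta-2,6-dienoate
Product: 11 methyl (2E,5S,6E)-8-(benzyloxy)-5-(tert-butyldimethylsilyloxy)-3,7-dimethylocta-2,6-dienoate
Conditions: TBSCl (1.3 equiv), imidazole (2.5 equiv), DMF, rt
Reagents that add atoms: tert-butyldimethylsilyl chloride, CC(C)(C)[Si](C)(C)Cl
Why: Corey silylation masks the carbinol so that an acid chloride can be made, and it supplies the bulk that steers step 9.

**Step 8**
Reactants: 11 TBS ether ester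
Product: 12 (2E,5S,6E)-8-(benzyloxy)-5-(tert-butyldimethylsilyloxy)-3,7-dimethylocta-2,6-dienoic acid
Conditions: LiOH (5 equiv), THF/MeOH/H2O, 45 °C; then 1 M HCl to pH 4
Reagents that add atoms: lithium hydroxide, [Li+].[OH-]
Why: Saponification of the methyl ester leaves the secondary TBS ether, the benzyl ether and both alkene geometries intact.

**Step 9**
Reactants: 12 dienoic acid
Product: 15 (1R,4S,5R,7R)-7-[(benzyloxy)methyl]-4-(tert-butyldimethylsilyloxy)-7-methyl-2-methylidenebicyclo[3.1.1]heptan-6-one, via acid chloride 13 (not isolated), via vinylketene 14 (not isolated)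
Conditions: Me2C=C(Cl)NMe2 (1.1 equiv), CH2Cl2, 0 °C; then slow addition to Et3N (5 equiv), toluene, reflux, 0.005 M
Reagents that add atoms: none
Why: Dehydrochlorination at the methyl group cis to COCl gives the vinylketene, whose crossed intramolecular [2+2] cycloaddition (C5 to C11, C4 to the more substituted C10) is suprafacial on the E-alkene (CH2OBn anti, CH3 syn) and takes place on a single alkene face because allylic 1,3-strain holds C1–H against the C10 methyl, so the C1 carbinol sets C4, C10 and C11.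

**Step 10**
Reactants: 15 bicyclic ketone; 16 triethyl phosphonoacetate
Product: 18 ethyl 2-{7-[(benzyloxy)methyl]-4-(tert-butyldimethylsilyloxy)-7-methyl-2-methylidenebicyclo[3.1.1]heptan-6-ylidene}acetate (mixture of alkene isomers), via sodium phosphonate 17 (not isolated)
Conditions: NaH (2.0 equiv), 16 (2.2 equiv), THF, 0 °C; then 15, reflux
Reagents that add atoms: none
Why: Horner–Wadsworth–Emmons olefination works on this strained ketone, which cannot enolise at its bridgeheads, and it brings in C6 and C7; the alkene geometry is irrelevant.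

**Step 11**
Reactants: 18 exocyclic enoate
Product: 19 ethyl 2-{7-[(benzyloxy)methyl]-4-hydroxy-7-methyl-2-methylidenebicyclo[3.1.1]heptan-6-ylidene}acetate
Conditions: Bu4NF (1.5 equiv), THF, 0 °C to rt
Reagents that add atoms: none
Why: Fluoride desilylation frees the C1 hydroxyl that is needed as the directing group in step 12.

**Step 12**
Reactants: 19 hydroxy enoate
Product: 20 ethyl 2-{7-[(benzyloxy)methyl]-4-hydroxy-2,7-dimethylbicyclo[3.1.1]heptan-6-yl}acetate (C5-H syn; CH2CO2Et anti; C3 methyl on the C10 side)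
Conditions: [Ir(cod)(PCy3)(py)]PF6 (5 mol %), H2 (1 atm), CH2Cl2, rt
Reagents that add atoms: none
Why: In this hydroxyl-directed homogeneous hydrogenation the C1 hydroxyl sits on the syn side next to C5 and binds iridium, and CH2OBn blocks the anti face, so hydrogen reaches C5 from the syn face and places the acetate chain anti beside C9, while the C3 methylidene is saturated as well (its stereocentre is erased in step 28).

**Step 13**
Reactants: 20 hydroxy ester
Product: 21 ethyl 2-{7-[(benzyloxy)methyl]-4-(tert-butyldimethylsilyloxy)-2,7-dimethylbicyclo[3.1.1]heptan-6-yl}acetate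
Conditions: TBSOTf (1.3 equiv), 2,6-lutidine (2 equiv), CH2Cl2, 0 °C
Reagents that add atoms: tert-butyldimethylsilyl triflate, CC(C)(C)[Si](C)(C)OS(=O)(=O)C(F)(F)F
Why: Silylation with the triflate re-protects the hindered C1 alcohol for the enolate, hydride and Grignard steps, and the group is orthogonal to the benzyl ether.

**Step 14**
Reactants: 21 TBS ether ester
Product: 23 ethyl 2-{bicyclic core of 21}propanoate (C6 epimers), via lithium enolate 22 (not isolated)
Conditions: LiN(iPr)2 (1.3 equiv), THF, −78 °C; MeI (3 equiv), −78 to 0 °C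
Reagents that add atoms: iodomethane, CI
Why: The ester α-carbon C6 is the only acidic position, so this enolate alkylation is clean; the new centre is removed in step 15.

**Step 15**
Reactants: 23 monomethyl ester
Product: 25 ethyl 2-{7-[(benzyloxy)methyl]-4-(tert-butyldimethylsilyloxy)-2,7-dimethylbicyclo[3.1.1]heptan-6-yl}-2-methylpropanoate, via lithium enolate 24 (not isolated)
Conditions: LiN(iPr)2 (2 equiv), THF/DMPU, −78 to −20 °C; MeI (5 equiv), −78 °C to rt
Reagents that add atoms: iodomethane, CI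
Why: A second enolate methylation with the small electrophile MeI and DMPU completes the quaternary C6 without ever placing a cation or radical next to the cyclobutane.

**Step 16**
Reactants: 25 gem-dimethyl ester
Product: 26 2-{7-[(benzyloxy)methyl]-4-(tert-butyldimethylsilyloxy)-2,7-dimethylbicyclo[3.1.1]heptan-6-yl}-2-methylpropan-1-ol
Conditions: LiAlH4 (2 equiv), Et2O, 0 °C to rt
Reagents that add atoms: none
Why: LiAlH4 reduces even a pivalate-type ester fully, and both ethers are inert to it.

**Step 17**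
Reactants: 26 neopentyl alcohol
Product: 27 2-{7-[(benzyloxy)methyl]-4-(tert-butyldimethylsilyloxy)-2,7-dimethylbicyclo[3.1.1]heptan-6-yl}-2-methylpropanal
Conditions: Dess–Martin periodinane (1.3 equiv), CH2Cl2, rt
Reagents that add atoms: none
Why: Dess–Martin oxidation gives the C7 aldehyde, which cannot enolise, under mild conditions.

**Step 18**
Reactants: 27 C7 aldehyde
Product: 28 3-{7-[(benzyloxy)methyl]-4-(tert-butyldimethylsilyloxy)-2,7-dimethylbicyclo[3.1.1]heptan-6-yl}-3-methylbutan-2-ol (C7 epimers)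
Conditions: MeMgBr (2 equiv), Et2O, −78 to 0 °C; then H2O
Reagents that add atoms: methylmagnesium bromide, C[Mg]Br
Why: Grignard addition brings in C8; the carbinol configuration does not matter because it is oxidised in step 20.

**Step 19**
Reactants: 28 secondary alcohol
Product: 29 3-[4-(tert-butyldimethylsilyloxy)-7-(hydroxymethyl)-2,7-dimethylbicyclo[3.1.1]heptan-6-yl]-3-methylbutan-2-ol
Conditions: H2 (1 atm), Pd/C (10 wt %), EtOH, rt
Reagents that add atoms: none
Why: Hydrogenolysis removes the benzyl ether cleanly because the molecule has no alkene at this stage and the TBS ether is inert.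

**Step 20**
Reactants: 29 diol
Product: 30 4-(tert-butyldimethylsilyloxy)-2,7-dimethyl-6-(2-methyl-3-oxobutan-2-yl)bicyclo[3.1.1]heptane-7-carbaldehyde
Conditions: Dess–Martin periodinane (3 equiv), CH2Cl2, rt
Reagents that add atoms: none
Why: A double Dess–Martin oxidation gives the C7 methyl ketone and the C9 aldehyde, held side by side on the anti face of the cyclobutane.

**Step 21**
Reactants: 30 keto aldehyde
Product: 32 (1S,3S)-1-(tert-butyldimethylsilyloxy)longipin-8-en-7-one, via aldol 31 (not isolated)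
Conditions: KOH (0.5 equiv), MeOH, rt to 50 °C
Reagents that add atoms: none
Why: In this intramolecular aldol condensation only C8 can enolise and only the C9 aldehyde is within reach, so the seven-membered ring closes unambiguously, and E1cB loss of water removes the uncontrolled C9 carbinol.

**Step 22**
Reactants: 32 tricyclic enone
Product: 33 (1S,3S)-1-(tert-butyldimethylsilyloxy)-9-(4,4,5,5-tetramethyl-1,3,2-dioxaborolan-2-yl)longipinan-7-one (boron on the C11 side of the seven-membered ring)
Conditions: CuCl (5 mol %), NaOtBu (10 mol %), 2,3-bis(tert-butylmethylphosphino)quinoxaline (QuinoxP*, 6 mol %), B2pin2 (1.2 equiv), MeOH (2 equiv), THF, rt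
Reagents that add atoms: bis(pinacolato)diboron, CC1(C)OB(OC1(C)C)B1OC(C)(C)C(C)(C)O1
Why: The two faces of the enone differ only through remote groups, so in this copper-catalysed enantioselective conjugate borylation the chiral phosphine–copper boryl decides the face and sets C9.

**Step 23**
Reactants: 33 β-boryl ketone
Product: 34 (1S,3S,9R)-1-(tert-butyldimethylsilyloxy)-9-hydroxylongipinan-7-one
Conditions: NaBO3·4H2O (5 equiv), THF/H2O, rt
Reagents that add atoms: sodium perborate, [Na+].[Na+].O[B-]1(O)OO[B-](O)(O)OO1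
Why: Perborate oxidation replaces C–B by C–O with retention and is mild enough to avoid retro-aldol cleavage or dehydration.

**Step 24**
Reactants: 34 β-hydroxy ketone; 35 3-methylbutanal (isovaleraldehyde)
Product: 37 (1S,3S,7R,9R)-1-(tert-butyldimethylsilyloxy)-7-hydroxylongipinan-9-yl 3-methylbutanoate, via hemiacetal 36 (not isolated)
Conditions: SmI2 (0.3 equiv), 35 (6 equiv), THF, −10 °C
Reagents that add atoms: none
Why: In the Evans–Tishchenko reaction the samarium-bound hemiacetal on O9 passes its hydride to C7 from the face that carries O9, which sets the 7,9-anti relationship, installs the isovalerate on O9 and leaves only O7 free.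

**Step 25**
Reactants: 37 hydroxy isovalerate; 38 3-methylbut-2-enoic acid (senecioic acid)
Product: 40 (1S,3S,7R,9R)-1-(tert-butyldimethylsilyloxy)-9-(3-methylbutanoyloxy)longipinan-7-yl 3-methylbut-2-enoate, via mixed anhydride 39 (not isolated)
Conditions: 38 (3 equiv), 2,4,6-trichlorobenzoyl chloride (3 equiv), Et3N (6 equiv), toluene, rt; then 37, DMAP (3 equiv), 60 °C
Reagents that add atoms: none
Why: Yamaguchi esterification acylates the hindered neopentyl-type C7 alcohol and avoids the deconjugation seen with senecioyl chloride and amine bases.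

**Step 26**
Reactants: 40 diester TBS ether
Product: 41 (1S,3S,7R,9R)-1-hydroxy-9-(3-methylbutanoyloxy)longipinan-7-yl 3-methylbut-2-enoate
Conditions: HF·pyridine, THF/pyridine, 0 °C to rt
Reagents that add atoms: none
Why: Buffered HF removes the silyl ether without ester cleavage or acyl migration.

**Step 27**
Reactants: 41 C1 alcohol
Product: 42 (3S,7R,9R)-9-(3-methylbutanoyloxy)-1-oxolongipinan-7-yl 3-methylbut-2-enoate
Conditions: Dess–Martin periodinane (1.5 equiv), CH2Cl2, rt
Reagents that add atoms: none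
Why: Dess–Martin oxidation turns the now spent C1 control centre into the ketone of the target.

**Step 28**
Reactants: 42 saturated ketone
Product: 44 (4R,5S,7R,9R,10R,11R)-9-(3-methylbutanoyloxy)-1-oxolongipin-2-en-7-yl 3-methylbut-2-enoate (target), via silyl enol ether 43 (not isolated)
Conditions: TMSOTf (1.5 equiv), Et3N (3 equiv), CH2Cl2, 0 °C; then Pd(OAc)2 (1.1 equiv), MeCN, rt to 40 °C
Reagents that add atoms: none
Why: In the Saegusa–Ito oxidation the ketone can enolise only toward C2 (C11 is a bridgehead), soft enolisation spares the esters, and syn β-hydride elimination of C3–H gives the C2=C3 enone and erases the C3 centre.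

**Compound list**
1 | prenyl acetate | CC(C)=CCOC(C)=O | starting material
2 | (2E)-4-hydroxy-3-methylbut-2-en-1-yl acetate | CC(=O)OC/C=C(\C)CO | intermediate
3 | (2E)-4-(benzyloxy)-3-methylbut-2-en-1-yl acetate | CC(=O)OC/C=C(\C)COCc1ccccc1 | intermediate
4 | (2E)-4-(benzyloxy)-3-methylbut-2-en-1-ol | OC/C=C(\C)COCc1ccccc1 | intermediate
5 | (2E)-4-(benzyloxy)-3-methylbut-2-enal | O=C/C=C(\C)COCc1ccccc1 | intermediate
6 | methyl 3-methylbut-2-enoate | COC(=O)C=C(C)C | starting material
7 | lithium dienolate of 6 | [Li+].[O-]C(OC)=CC(C)=C | intermediate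
8 | tert-butyl[(1-methoxy-3-methylbuta-1,3-dien-1-yl)oxy]dimethylsilane | C=C(C)C=C(OC)O[Si](C)(C)C(C)(C)C | intermediate
9 | trichlorosilyl ether of 10 | COC(=O)/C=C(\C)C[C@H](O[Si](Cl)(Cl)Cl)/C=C(\C)COCc1ccccc1 | intermediate
10 | methyl (2E,5S,6E)-8-(benzyloxy)-5-hydroxy-3,7-dimethylocta-2,6-dienoate | COC(=O)/C=C(\C)C[C@H](O)/C=C(\C)COCc1ccccc1 | intermediate
11 | 5-O-TBS ether of 10 | COC(=O)/C=C(\C)C[C@H](O[Si](C)(C)C(C)(C)C)/C=C(\C)COCc1ccccc1 | intermediate
12 | (2E,5S,6E)-8-(benzyloxy)-5-(TBSO)-3,7-dimethylocta-2,6-dienoic acid | OC(=O)/C=C(\C)C[C@H](O[Si](C)(C)C(C)(C)C)/C=C(\C)COCc1ccccc1 | intermediate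
13 | acid chloride of 12 | ClC(=O)/C=C(\C)C[C@H](O[Si](C)(C)C(C)(C)C)/C=C(\C)COCc1ccccc1 | intermediate
14 | vinylketene | O=C=CC(=C)C[C@H](O[Si](C)(C)C(C)(C)C)/C=C(\C)COCc1ccccc1 | intermediate
15 | (1R,4S,5R,7R)-7-[(benzyloxy)methyl]-4-(TBSO)-7-methyl-2-methylidenebicyclo[3.1.1]heptan-6-one | O=C1[C@@H]2C(=C)C[C@H](O[Si](C)(C)C(C)(C)C)[C@H]1[C@]2(C)COCc1ccccc1 | intermediate
16 | triethyl phosphonoacetate | CCOC(=O)CP(=O)(OCC)OCC | starting material
17 | sodium salt of 16 | [Na+].CCOC(=O)[CH-]P(=O)(OCC)OCC | intermediate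
18 | exocyclic enoate (alkene isomers) | CCOC(=O)C=C1[C@@H]2C(=C)C[C@H](O[Si](C)(C)C(C)(C)C)[C@H]1[C@]2(C)COCc1ccccc1 | intermediate
19 | C1-hydroxy enoate | CCOC(=O)C=C1[C@@H]2C(=C)C[C@H](O)[C@H]1[C@]2(C)COCc1ccccc1 | intermediate
20 | saturated hydroxy ester (C6 chain anti) | CCOC(=O)C[C@H]1[C@@H]2[C@@H](C)C[C@H](O)[C@H]1[C@]2(C)COCc1ccccc1 | intermediate
21 | TBS ether of 20 | CCOC(=O)C[C@H]1[C@@H]2[C@@H](C)C[C@H](O[Si](C)(C)C(C)(C)C)[C@H]1[C@]2(C)COCc1ccccc1 | intermediate
22 | lithium enolate of 21 | [Li+].CCOC([O-])=C[C@H]1[C@@H]2[C@@H](C)C[C@H](O[Si](C)(C)C(C)(C)C)[C@H]1[C@]2(C)COCc1ccccc1 | intermediate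
23 | monomethyl ester (C6 epimers) | CCOC(=O)C(C)[C@H]1[C@@H]2[C@@H](C)C[C@H](O[Si](C)(C)C(C)(C)C)[C@H]1[C@]2(C)COCc1ccccc1 | intermediate
24 | lithium enolate of 23 | [Li+].CCOC([O-])=C(C)[C@H]1[C@@H]2[C@@H](C)C[C@H](O[Si](C)(C)C(C)(C)C)[C@H]1[C@]2(C)COCc1ccccc1 | intermediate
25 | gem-dimethyl ester | CCOC(=O)C(C)(C)[C@H]1[C@@H]2[C@@H](C)C[C@H](O[Si](C)(C)C(C)(C)C)[C@H]1[C@]2(C)COCc1ccccc1 | intermediate
26 | neopentyl alcohol | OCC(C)(C)[C@H]1[C@@H]2[C@@H](C)C[C@H](O[Si](C)(C)C(C)(C)C)[C@H]1[C@]2(C)COCc1ccccc1 | intermediate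
27 | C7 aldehyde | O=CC(C)(C)[C@H]1[C@@H]2[C@@H](C)C[C@H](O[Si](C)(C)C(C)(C)C)[C@H]1[C@]2(C)COCc1ccccc1 | intermediate
28 | C7 secondary alcohol (epimers) | CC(O)C(C)(C)[C@H]1[C@@H]2[C@@H](C)C[C@H](O[Si](C)(C)C(C)(C)C)[C@H]1[C@]2(C)COCc1ccccc1 | intermediate
29 | C7,C9 diol | CC(O)C(C)(C)[C@H]1[C@@H]2[C@@H](C)C[C@H](O[Si](C)(C)C(C)(C)C)[C@H]1[C@]2(C)CO | intermediate
30 | keto aldehyde | CC(=O)C(C)(C)[C@H]1[C@@H]2[C@@H](C)C[C@H](O[Si](C)(C)C(C)(C)C)[C@H]1[C@]2(C)C=O | intermediate
31 | aldol (C9 epimers) | O=C1CC(O)[C@@]2(C)[C@@H]3[C@@H](O[Si](C)(C)C(C)(C)C)C[C@H](C)[C@H]2[C@@H]3C1(C)C | intermediate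
32 | (1S,3S)-1-(TBSO)longipin-8-en-7-one | O=C1C=C[C@@]2(C)[C@@H]3[C@@H](O[Si](C)(C)C(C)(C)C)C[C@H](C)[C@H]2[C@@H]3C1(C)C | intermediate
33 | 9-boryl ketone | O=C1C[C@@H](B4OC(C)(C)C(C)(C)O4)[C@@]2(C)[C@@H]3[C@@H](O[Si](C)(C)C(C)(C)C)C[C@H](C)[C@H]2[C@@H]3C1(C)C | intermediate
34 | (1S,3S,9R)-1-(TBSO)-9-hydroxylongipinan-7-one | O=C1C[C@@H](O)[C@@]2(C)[C@@H]3[C@@H](O[Si](C)(C)C(C)(C)C)C[C@H](C)[C@H]2[C@@H]3C1(C)C | intermediate
35 | 3-methylbutanal | CC(C)CC=O | starting material
36 | O9 hemiacetal of 34 and 35 | O=C1C[C@@H](OC(O)CC(C)C)[C@@]2(C)[C@@H]3[C@@H](O[Si](C)(C)C(C)(C)C)C[C@H](C)[C@H]2[C@@H]3C1(C)C | intermediate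
37 | 7-hydroxy 9-isovalerate | O[C@@H]1C[C@@H](OC(=O)CC(C)C)[C@@]2(C)[C@@H]3[C@@H](O[Si](C)(C)C(C)(C)C)C[C@H](C)[C@H]2[C@@H]3C1(C)C | intermediate
38 | 3-methylbut-2-enoic acid | CC(C)=CC(=O)O | starting material
39 | 3-methylbut-2-enoic 2,4,6-trichlorobenzoic anhydride | CC(C)=CC(=O)OC(=O)c1c(Cl)cc(Cl)cc1Cl | intermediate
40 | 7-senecioate 9-isovalerate 1-TBS ether | CC(C)=CC(=O)O[C@@H]1C[C@@H](OC(=O)CC(C)C)[C@@]2(C)[C@@H]3[C@@H](O[Si](C)(C)C(C)(C)C)C[C@H](C)[C@H]2[C@@H]3C1(C)C | intermediate
41 | C1 alcohol diester | CC(C)=CC(=O)O[C@@H]1C[C@@H](OC(=O)CC(C)C)[C@@]2(C)[C@@H]3[C@@H](O)C[C@H](C)[C@H]2[C@@H]3C1(C)C | intermediate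
42 | saturated C1 ketone diester | CC(C)=CC(=O)O[C@@H]1C[C@@H](OC(=O)CC(C)C)[C@@]2(C)[C@@H]3C(=O)C[C@H](C)[C@H]2[C@@H]3C1(C)C | intermediate
43 | C1 trimethylsilyl enol ether | CC(C)=CC(=O)O[C@@H]1C[C@@H](OC(=O)CC(C)C)[C@@]2(C)[C@@H]3C(O[Si](C)(C)C)=C[C@H](C)[C@H]2[C@@H]3C1(C)C | intermediate
44 | (4R,5S,7R,9R,10R,11R)-9-isovaleroyloxy-7-senecioyloxylongipin-2-en-1-one (CNP0214473.1) | CC(C)=CC(=O)O[C@@H]1C[C@@H](OC(=O)CC(C)C)[C@@]2(C)[C@@H]3C(=O)C=C(C)[C@H]2[C@@H]3C1(C)C | target

**Totals**
Total step count: 28. Longest linear sequence: 27 (steps 1–4 and 6–28; step 5 is a one-step branch).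

**Steps most likely to fail**

Step 9. The alkene carries two allylic C–O bonds, so it is a weaker partner than the geranyl-type alkenes for which this cycloaddition is known, and ketene oligomerisation may win. The fallback replaces the ketene by a much more electrophilic keteniminium ion that cannot dimerise. It sets out from acid 12, which is coupled with pyrrolidine (EDC·HCl, HOBt, CH2Cl2) to the pyrrolidine amide F1. Tf2O and 2,4,6-collidine in warm 1,2-dichloroethane convert this into the vinylketeniminium triflate F2. F2 closes in the same crossed sense, under the same allylic-strain control, to the cyclobutaniminium triflate F3. Hydrolysis with aqueous NaHCO3 returns to the route at ketone 15.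

Step 22. The β-carbon is neopentyl, so the copper boryl may add slowly or with poor face control. The fallback sets C9 by a stereochemical relay from a reagent-controlled ketone reduction. It sets out from enone 32. Reduction with Me-CBS oxazaborolidine and BH3·SMe2 (large group C6, small group the alkene) gives the allylic alcohol F4 with the 7-OH on the C11 side. VO(acac)2/t-BuOOH then epoxidises syn to that hydroxyl to give the epoxy alcohol F5. Dess–Martin oxidation gives the epoxy ketone F6. SmI2 in THF/MeOH at −90 °C cleaves only the C8–O bond and comes back to the route at β-hydroxy ketone 34.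

Step 24. The hydride transfer has to reach a ketone flanked by a quaternary carbon inside a ring, and retro-aldol leakage would scramble C9. The fallback separates acylation from reduction. It sets out from 34, which is esterified with isovaleric anhydride and catalytic Sc(OTf)3 in MeCN at −20 °C (no basic catalyst, so no β-elimination) to the β-isovaleroyloxy ketone F7. Reagent-controlled reduction with stoichiometric Me-CBS oxazaborolidine and catecholborane in toluene at −40 °C then delivers hydride to C7 from the C11 side and rejoins the route at 37.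

**Further compounds**
F1 | step 9 | pyrrolidine amide of 12 | O=C(/C=C(\C)C[C@H](O[Si](C)(C)C(C)(C)C)/C=C(\C)COCc1ccccc1)N1CCCC1
F2 | step 9 | vinylketeniminium triflate | C=C(C=C=[N+]1CCCC1)C[C@H](O[Si](C)(C)C(C)(C)C)/C=C(\C)COCc1ccccc1.[O-]S(=O)(=O)C(F)(F)F
F3 | step 9 | cyclobutaniminium triflate | [N+]4(CCCC4)=C1[C@@H]2C(=C)C[C@H](O[Si](C)(C)C(C)(C)C)[C@H]1[C@]2(C)COCc3ccccc3.[O-]S(=O)(=O)C(F)(F)F
F4 | step 22 | allylic alcohol (7-OH on the C11 side) | O[C@H]1C=C[C@@]2(C)[C@@H]3[C@@H](O[Si](C)(C)C(C)(C)C)C[C@H](C)[C@H]2[C@@H]3C1(C)C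
F5 | step 22 | syn 8,9-epoxy alcohol | O[C@H]1[C@H]2O[C@H]2[C@@]3(C)[C@@H]4[C@@H](O[Si](C)(C)C(C)(C)C)C[C@H](C)[C@H]3[C@@H]4C1(C)C
F6 | step 22 | 8,9-epoxy ketone | O=C1[C@H]2O[C@H]2[C@@]3(C)[C@@H]4[C@@H](O[Si](C)(C)C(C)(C)C)C[C@H](C)[C@H]3[C@@H]4C1(C)C
F7 | step 24 | β-isovaleroyloxy ketone | O=C1C[C@@H](OC(=O)CC(C)C)[C@@]2(C)[C@@H]3[C@@H](O[Si](C)(C)C(C)(C)C)C[C@H](C)[C@H]2[C@@H]3C1(C)C
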